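**Retrosynthetic overview**

1. The target comes from hydroquinone 27 by mild oxidation; 27 comes from a one-pot union of three components: the C48 terminal alkyne 18, AlMe3 and the 4-(buta-2,3-dien-2-yl)-4-silyloxycyclobutenone 23.
2. Ring order: the only ring enters as the four-membered ring of dimethyl squarate and becomes six-membered in step 14 (4π opening, then 6π closure onto the allene, two atoms more); no other ring is made.
3. Enabling feature: ring atoms C1–C4 (C=O, C–OMe, C–OMe, C=O) are an intact squarate C4 unit, and ring C5 (with its CH3), C6 and the benzylic CH2 are a 1-methylallenyl unit. Because that CH2 is ortho to the C1 oxygen it can emerge as the exocyclic carbon of an ortho-quinone methide, and the adjacent (E)-CH=C(CH3) is what syn-methylalumination of a terminal alkyne supplies.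
4. Alkyne 18 comes from geranylgeraniol plus a C3 propargyl unit (isoprene units 2–5, counted from the ring), farnesyl sulfone (units 6–8) and (R)-citronellyl bromide (units 9–10, the only stereocentre, from the chiral pool). The pieces are joined by sulfone alkylation/desulfonylation and a copper-catalysed Grignard coupling after E-selective SeO2 ω-oxidations.

Key step: step 14

Remark: all-E geranylgeraniol, (2E,6E)-farnesyl bromide, (R)-citronellyl bromide, dimethyl squarate, 1-bromobut-2-yne and 1-(trimethylsilyl)propyne are taken as purchased materials.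
Remark: the sulfonyl-bearing carbon of 12 and C4 of 22 and 23 are formed without control; both centres are destroyed later (steps 8 and 14), so nothing depends on them.
Remark: hydroquinone 27 is air-sensitive and should be carried into step 15 as crude material under argon.

**Step 1**
Reactants: 1 (2E,6E,10E)-geranylgeraniol
Product: 2 (2E,6E,10E)-1-bromo-3,7,11,15-tetramethylhexadeca-2,6,10,14-tetraene
Conditions: PBr3 (0.4 equiv), Et2O, −10 °C
Reagents that add atoms: phosphorus tribromide, `BrP(Br)Br`
Why: Bromination of a primary allylic alcohol with PBr3 at low temperature should proceed by SN2 at the unhindered carbon without allylic transposition or loss of the 2E geometry.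

**Step 2**
Reactants: 2 geranylgeranyl bromide; 3 1-(trimethylsilyl)propyne
Product: 5 trimethyl[(5E,9E,13E)-6,10,14,18-tetramethylnonadeca-5,9,13,17-tetraen-1-yn-1-yl]silane, via 3-lithio-1-(trimethylsilyl)propyne 4 (not isolated)
Conditions: 3, n-BuLi, THF, −78 → −20 °C; then 2, −78 °C → rt
Reagents that add atoms: none
Why: Alkylation of the silyl-stabilised propargylic lithium reagent by the primary allylic bromide should occur by SN2 at the α-carbon of both partners, adding the C3 unit that later becomes C2–C4 of the first isoprene unit.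

**Step 3**
Reactants: 5 silyl enyne
Product: 6 (2E,6E,10E,14E)-2,6,10,14-tetramethyl-19-(trimethylsilyl)nonadeca-2,6,10,14-tetraen-18-yn-1-ol
Conditions: SeO2 (0.3 equiv), t-BuOOH, salicylic acid (cat.), CH2Cl2, 0 °C → rt, stopped at partial conversion
Reagents that add atoms: selenium dioxide, `O=[Se]=O`; tert-butyl hydroperoxide, `CC(C)(C)OO`
Why: Riley allylic oxidation (ene reaction followed by [2,3]-sigmatropic shift) should attack the most electron-rich and least hindered terminal isopropylidene group and oxidise its E-methyl group to the (E)-allylic alcohol, unreacted 5 being recycled.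

**Step 4**
Reactants: 6 ω-hydroxy silyl enyne
Product: 7 [(5E,9E,13E,17E)-19-bromo-6,10,14,18-tetramethylnonadeca-5,9,13,17-tetraen-1-yn-1-yl]trimethylsilane
Conditions: CBr4, PPh3, CH2Cl2, 0 °C
Reagents that add atoms: carbon tetrabromide, `BrC(Br)(Br)Br`
Why: The Appel reaction should convert the primary allylic alcohol into the bromide under neutral conditions without allylic shift and without touching the silylalkyne.

**Step 5**
Reactants: 8 (2E,6E)-farnesyl bromide
Product: 9 1-methyl-4-{[(2E,6E)-3,7,11-trimethyldodeca-2,6,10-trien-1-yl]sulfonyl}benzene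
Conditions: sodium p-toluenesulfinate, DMF, rt
Reagents that add atoms: sodium 4-methylbenzenesulfinate, `Cc1ccc(cc1)S(=O)[O-].[Na+]`
Why: S-alkylation of the sulfinate by SN2 displacement of the primary allylic bromide should give the allylic sulfone with the 2E geometry intact.

**Step 6**
Reactants: 9 farnesyl p-tolyl sulfone
Product: 10 (2E,6E,10E)-2,6,10-trimethyl-12-(4-methylbenzenesulfonyl)dodeca-2,6,10-trien-1-ol
Conditions: SeO2 (0.3 equiv), t-BuOOH, salicylic acid (cat.), CH2Cl2, 0 °C → rt, stopped at partial conversion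
Reagents that add atoms: selenium dioxide, `O=[Se]=O`; tert-butyl hydroperoxide, `CC(C)(C)OO`
Why: Riley oxidation should again select the terminal isopropylidene group, the olefin next to the electron-withdrawing sulfonyl group being deactivated, and give the (E)-ω-alcohol.

**Step 7**
Reactants: 10 hydroxy sulfone; 7 ω-bromo silyl enyne
Product: 12 (2E,6E,10E,14E,18E,22E,26E)-2,6,10,14,18,22,26-heptamethyl-12-(4-methylbenzenesulfonyl)-31-(trimethylsilyl)hentriaconta-2,6,10,14,18,22,26-heptaen-30-yn-1-ol, via dilithiated hydroxy sulfone 11 (not isolated)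
Conditions: 10, n-BuLi (2.1 equiv), THF–DMPU, −78 °C; then 7, −78 → −30 °C; H2O
Reagents that add atoms: none
Why: Alkylation of the α-sulfonyl allylic carbanion (the alkoxide remaining a spectator) by the primary allylic bromide should take place at the sulfone α-carbon and by SN2 on the bromide, joining units 5 and 6 head to tail with all olefin geometries retained.

**Step 8**
Reactants: 12 coupled hydroxy sulfone
Product: 13 (2E,6E,10E,14E,18E,22E,26E)-2,6,10,14,18,22,26-heptamethyl-31-(trimethylsilyl)hentriaconta-2,6,10,14,18,22,26-heptaen-30-yn-1-ol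
Conditions: PdCl2(dppp) (5 mol %), LiBHEt3, THF, 0 °C → rt
Reagents that add atoms: none
Why: In this palladium-catalysed reductive desulfonylation zerovalent palladium ionises the allylic sulfone and hydride is delivered to the less substituted allyl terminus, which should keep the position and E geometry of the trisubstituted olefin, while the ω-hydroxyl, present as its lithium alkoxide, is not ionised.

**Step 9**
Reactants: 13 C31 ω-alcohol
Product: 14 [(5E,9E,13E,17E,21E,25E,29E)-31-bromo-6,10,14,18,22,26,30-heptamethylhentriaconta-5,9,13,17,21,25,29-heptaen-1-yn-1-yl]trimethylsilane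
Conditions: CBr4, PPh3, CH2Cl2, 0 °C
Reagents that add atoms: carbon tetrabromide, `BrC(Br)(Br)Br`
Why: The Appel reaction should again give the primary (E)-allylic bromide without transposition.

**Step 10**
Reactants: 14 C31 ω-bromide; 15 (R)-citronellyl bromide
Product: 17 trimethyl[(5E,9E,13E,17E,21E,25E,29E,34S)-6,10,14,18,22,26,30,34,38-nonamethylnonatriaconta-5,9,13,17,21,25,29,37-octaen-1-yn-1-yl]silane, via (R)-citronellylmagnesium bromide 16 (not isolated)
Conditions: 15, Mg, THF, rt; then 14, Li2CuCl4 (3 mol %), THF, −78 → −20 °C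
Reagents that add atoms: none
Why: Copper-catalysed cross-coupling of a primary alkyl Grignard reagent with a primary allylic bromide in THF should go by α-substitution with retention of the E geometry, and the stereocentre of 15, which is not involved, is carried over unchanged to become C35 (S) of the target.

**Step 11**
Reactants: 17 silylated C48 enyne
Product: 18 (5E,9E,13E,17E,21E,25E,29E,34S)-6,10,14,18,22,26,30,34,38-nonamethylnonatriaconta-5,9,13,17,21,25,29,37-octaen-1-yne
Conditions: K2CO3, MeOH–THF, rt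
Reagents that add atoms: none
Why: Base-catalysed methanolysis of the C(sp)–Si bond should free the terminal alkyne without affecting the olefins.

**Step 12**
Reactants: 19 dimethyl squarate; 20 1-bromobut-2-yne
Product: 22 4-(buta-2,3-dien-2-yl)-4-hydroxy-2,3-dimethoxycyclobut-2-en-1-one (racemic), via but-2-ynylindium dibromide 21 (not isolated)
Conditions: In powder, DMF, rt; aq NH4Cl
Reagents that add atoms: none
Why: In this Barbier-type indium-mediated reaction a γ-substituted propargylindium reagent should react at its γ-carbon (SE2′) in a 1,2-addition to one of the two equivalent, highly electrophilic squarate carbonyls, giving the α-allenyl tertiary alcohol.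

**Step 13**
Reactants: 22 allenyl cyclobutenol
Product: 23 4-(buta-2,3-dien-2-yl)-2,3-dimethoxy-4-[(trimethylsilyl)oxy]cyclobut-2-en-1-one (racemic)
Conditions: TMSCl, imidazole, DMF, 0 °C
Reagents that add atoms: chlorotrimethylsilane, `C[Si](C)(C)Cl`
Why: Standard silylation of the tertiary alcohol should mask the acidic OH toward the alane and provide the outward-rotating donor group needed in step 14.

**Step 14**
Reactants: 18 C48 terminal alkyne; 23 silyloxy allenylcyclobutenone
Product: 27 2,3-dimethoxy-5-methyl-6-[(2E,6E,10E,14E,18E,22E,26E,30E,35S)-3,7,11,15,19,23,27,31,35,39-decamethyltetraconta-2,6,10,14,18,22,26,30,38-nonaen-1-yl]benzene-1,4-diol, via alkenyldimethylalane 24 (not isolated), via ortho-quinone methide 25 (not isolated), via dimethylaluminium aryloxide 26 (not isolated)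
Conditions: 18, AlMe3 (2 equiv), Cp2ZrCl2 (20 mol %), ClCH2CH2Cl, rt; evaporate volatiles and free AlMe3; toluene, 23 (1.2 equiv, slow addition), 85 °C, argon; then 1 M HCl, THF, 0 °C
Reagents that add atoms: trimethylaluminium, `C[Al](C)C`
Why: Proposed new method: syn-methylalumination of 18 (Negishi carboalumination) fixes the E-trisubstituted first olefin as alkenylalane 24; on heating, 23 undergoes conrotatory 4π opening of the C1–C4 bond with the siloxy group turning outward, which places the methylallenyl group cis to the ketene, and the resulting allenyl(vinyl)ketene closes by 6π electrocyclisation between the ketene carbon and the central allene carbon, turning the four-membered ring into the six-membered ring (two atoms more) as ortho-quinone methide 25. The Lewis-acidic alane should then bind the carbonyl oxygen of 25 and deliver its alkenyl group to the exocyclic CH2 through a six-membered transition state (1,4-addition with retention of olefin geometry), which aromatises the ring to aryloxide 26, and acidic work-up removes aluminium and the aryl silyl ether. The closest known reaction types are the thermal ring expansion of 4-allenylcyclobutenones to ortho-quinone methides, the conjugate addition of alkenylalanes to enones held in the s-cis form, and the 1,4-addition of Grignard reagents and alkenylboronates to ortho-quinone methides. No stereocentre is formed, the remote C35 centre is untouched, and the new olefin geometry is controlled by the syn-carbometalation. The step needs torquoselectivity (secured by the donor OSiMe3 at C4), 1,4- over 1,2-addition and alkenyl over methyl transfer (secured by the locked cisoid heterodiene, the gain of aromaticity and the faster migration of sp2 carbon), and trapping faster than quinone methide dimerisation (secured by slow addition of 23 to 24 after removal of free AlMe3).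

**Step 15**
Reactants: 27 hydroquinone
Product: 28 2,3-dimethoxy-5-methyl-6-[(2E,6E,10E,14E,18E,22E,26E,30E,35S)-3,7,11,15,19,23,27,31,35,39-decamethyltetraconta-2,6,10,14,18,22,26,30,38-nonaen-1-yl]cyclohexa-2,5-diene-1,4-dione (target)
Conditions: Ag2O, MgSO4, Et2O, rt
Reagents that add atoms: none
Why: Two-electron oxidation of a para-hydroquinone to the para-quinone by Ag2O is mild and should leave the nine olefins and the stereocentre untouched.

**Compound list**

1 | (2E,6E,10E)-3,7,11,15-tetramethylhexadeca-2,6,10,14-tetraen-1-ol (all-E geranylgeraniol) | `OC/C=C(\C)CC/C=C(\C)CC/C=C(\C)CCC=C(C)C` | starting material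
2 | (2E,6E,10E)-1-bromo-3,7,11,15-tetramethylhexadeca-2,6,10,14-tetraene | `BrC/C=C(\C)CC/C=C(\C)CC/C=C(\C)CCC=C(C)C` | intermediate
3 | trimethyl(prop-1-yn-1-yl)silane | `CC#C[Si](C)(C)C` | starting material
4 | (3-lithioprop-1-yn-1-yl)trimethylsilane | `[Li]CC#C[Si](C)(C)C` | intermediate
5 | trimethyl[(5E,9E,13E)-6,10,14,18-tetramethylnonadeca-5,9,13,17-tetraen-1-yn-1-yl]silane | `C[Si](C)(C)C#CCC/C=C(\C)CC/C=C(\C)CC/C=C(\C)CCC=C(C)C` | intermediate
6 | (2E,6E,10E,14E)-2,6,10,14-tetramethyl-19-(trimethylsilyl)nonadeca-2,6,10,14-tetraen-18-yn-1-ol | `C[Si](C)(C)C#CCC/C=C(\C)CC/C=C(\C)CC/C=C(\C)CC/C=C(\C)CO` | intermediate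
7 | [(5E,9E,13E,17E)-19-bromo-6,10,14,18-tetramethylnonadeca-5,9,13,17-tetraen-1-yn-1-yl]trimethylsilane | `C[Si](C)(C)C#CCC/C=C(\C)CC/C=C(\C)CC/C=C(\C)CC/C=C(\C)CBr` | intermediate
8 | (2E,6E)-1-bromo-3,7,11-trimethyldodeca-2,6,10-triene (farnesyl bromide) | `BrC/C=C(\C)CC/C=C(\C)CCC=C(C)C` | starting material
9 | 1-methyl-4-{[(2E,6E)-3,7,11-trimethyldodeca-2,6,10-trien-1-yl]sulfonyl}benzene | `Cc1ccc(cc1)S(=O)(=O)C/C=C(\C)CC/C=C(\C)CCC=C(C)C` | intermediate
10 | (2E,6E,10E)-2,6,10-trimethyl-12-(4-methylbenzenesulfonyl)dodeca-2,6,10-trien-1-ol | `Cc1ccc(cc1)S(=O)(=O)C/C=C(\C)CC/C=C(\C)CC/C=C(\C)CO` | intermediate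
11 | O,C12-dilithio derivative of 10 | `Cc1ccc(cc1)S(=O)(=O)C([Li])/C=C(\C)CC/C=C(\C)CC/C=C(\C)CO[Li]` | intermediate
12 | (2E,6E,10E,14E,18E,22E,26E)-2,6,10,14,18,22,26-heptamethyl-12-(4-methylbenzenesulfonyl)-31-(trimethylsilyl)hentriaconta-2,6,10,14,18,22,26-heptaen-30-yn-1-ol (racemic at C12) | `C[Si](C)(C)C#CCC/C=C(\C)CC/C=C(\C)CC/C=C(\C)CC/C=C(\C)CC(S(=O)(=O)c1ccc(C)cc1)/C=C(\C)CC/C=C(\C)CC/C=C(\C)CO` | intermediate
13 | (2E,6E,10E,14E,18E,22E,26E)-2,6,10,14,18,22,26-heptamethyl-31-(trimethylsilyl)hentriaconta-2,6,10,14,18,22,26-heptaen-30-yn-1-ol | `C[Si](C)(C)C#CCC/C=C(\C)CC/C=C(\C)CC/C=C(\C)CC/C=C(\C)CC/C=C(\C)CC/C=C(\C)CC/C=C(\C)CO` | intermediate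
14 | [(5E,9E,13E,17E,21E,25E,29E)-31-bromo-6,10,14,18,22,26,30-heptamethylhentriaconta-5,9,13,17,21,25,29-heptaen-1-yn-1-yl]trimethylsilane | `C[Si](C)(C)C#CCC/C=C(\C)CC/C=C(\C)CC/C=C(\C)CC/C=C(\C)CC/C=C(\C)CC/C=C(\C)CC/C=C(\C)CBr` | intermediate
15 | (6R)-8-bromo-2,6-dimethyloct-2-ene ((R)-citronellyl bromide) | `BrCC[C@H](C)CCC=C(C)C` | starting material
16 | [(3R)-3,7-dimethyloct-6-en-1-yl]magnesium bromide | `Br[Mg]CC[C@H](C)CCC=C(C)C` | intermediate
17 | trimethyl[(5E,9E,13E,17E,21E,25E,29E,34S)-6,10,14,18,22,26,30,34,38-nonamethylnonatriaconta-5,9,13,17,21,25,29,37-octaen-1-yn-1-yl]silane | `C[Si](C)(C)C#CCC/C=C(\C)CC/C=C(\C)CC/C=C(\C)CC/C=C(\C)CC/C=C(\C)CC/C=C(\C)CC/C=C(\C)CCC[C@H](C)CCC=C(C)C` | intermediate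
18 | (5E,9E,13E,17E,21E,25E,29E,34S)-6,10,14,18,22,26,30,34,38-nonamethylnonatriaconta-5,9,13,17,21,25,29,37-octaen-1-yne | `C#CCC/C=C(\C)CC/C=C(\C)CC/C=C(\C)CC/C=C(\C)CC/C=C(\C)CC/C=C(\C)CC/C=C(\C)CCC[C@H](C)CCC=C(C)C` | intermediate
19 | 3,4-dimethoxycyclobut-3-ene-1,2-dione (dimethyl squarate) | `COC1=C(OC)C(=O)C1=O` | starting material
20 | 1-bromobut-2-yne | `CC#CCBr` | starting material
21 | but-2-yn-1-ylindium dibromide | `CC#CC[In](Br)Br` | intermediate
22 | 4-(buta-2,3-dien-2-yl)-4-hydroxy-2,3-dimethoxycyclobut-2-en-1-one (racemic) | `COC1=C(OC)C(O)(C(C)=C=C)C1=O` | intermediate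
23 | 4-(buta-2,3-dien-2-yl)-2,3-dimethoxy-4-[(trimethylsilyl)oxy]cyclobut-2-en-1-one (racemic) | `COC1=C(OC)C(O[Si](C)(C)C)(C(C)=C=C)C1=O` | intermediate
24 | [(1E,5E,9E,13E,17E,21E,25E,29E,34S)-2,6,10,14,18,22,26,30,34,38-decamethylnonatriaconta-1,5,9,13,17,21,25,29,37-nonaen-1-yl]dimethylalumane | `C[Al](C)/C=C(\C)CC/C=C(\C)CC/C=C(\C)CC/C=C(\C)CC/C=C(\C)CC/C=C(\C)CC/C=C(\C)CC/C=C(\C)CCC[C@H](C)CCC=C(C)C` | intermediate
25 | 2,3-dimethoxy-5-methyl-6-methylidene-4-[(trimethylsilyl)oxy]cyclohexa-2,4-dien-1-one | `C=C1C(=O)C(OC)=C(OC)C(O[Si](C)(C)C)=C1C` | intermediate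
26 | dimethylaluminium 2,3-dimethoxy-5-methyl-6-[(2E,6E,10E,14E,18E,22E,26E,30E,35S)-3,7,11,15,19,23,27,31,35,39-decamethyltetraconta-2,6,10,14,18,22,26,30,38-nonaen-1-yl]-4-[(trimethylsilyl)oxy]phenoxide | `C[Al](C)Oc1c(OC)c(OC)c(O[Si](C)(C)C)c(C)c1C/C=C(\C)CC/C=C(\C)CC/C=C(\C)CC/C=C(\C)CC/C=C(\C)CC/C=C(\C)CC/C=C(\C)CC/C=C(\C)CCC[C@H](C)CCC=C(C)C` | intermediate
27 | 2,3-dimethoxy-5-methyl-6-[(2E,6E,10E,14E,18E,22E,26E,30E,35S)-3,7,11,15,19,23,27,31,35,39-decamethyltetraconta-2,6,10,14,18,22,26,30,38-nonaen-1-yl]benzene-1,4-diol | `Oc1c(OC)c(OC)c(O)c(C)c1C/C=C(\C)CC/C=C(\C)CC/C=C(\C)CC/C=C(\C)CC/C=C(\C)CC/C=C(\C)CC/C=C(\C)CC/C=C(\C)CCC[C@H](C)CCC=C(C)C` | intermediate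
28 | 2,3-dimethoxy-5-methyl-6-[(2E,6E,10E,14E,18E,22E,26E,30E,35S)-3,7,11,15,19,23,27,31,35,39-decamethyltetraconta-2,6,10,14,18,22,26,30,38-nonaen-1-yl]cyclohexa-2,5-diene-1,4-dione | `COC1=C(OC)C(=O)C(C/C=C(\C)CC/C=C(\C)CC/C=C(\C)CC/C=C(\C)CC/C=C(\C)CC/C=C(\C)CC/C=C(\C)CC/C=C(\C)CCC[C@H](C)CCC=C(C)C)=C(C)C1=O` | target

**Step count**

Total steps: 15. Longest linear sequence: 11 steps (1, 2, 3, 4, 7, 8, 9, 10, 11, 14, 15, from geranylgeraniol).

**Steps most likely to fail, with fallbacks**

1. Step 14 (proposed new method). What may go wrong: the alane may add 1,2 to the cyclobutenone carbonyl or transfer methyl instead of alkenyl, or the quinone methide may dimerise before it is trapped. The fallback uses known chemistry and still forms the ring by four-to-six ring expansion. It sets out from 19 and from 24 (generated from 18 as in step 14) and returns at 27. From 19, 1-propynyllithium (THF, −78 °C) should give 4-hydroxy-2,3-dimethoxy-4-(prop-1-yn-1-yl)cyclobut-2-en-1-one F1. Thermolysis of F1 in refluxing p-xylene (Moore rearrangement through the enynylketene, with hydrogen shift) should give 2,3-dimethoxy-5-methylcyclohexa-2,5-diene-1,4-dione F2. Separately, 24 is converted with n-BuLi and then paraformaldehyde into (2E,6E,10E,14E,18E,22E,26E,30E,35S)-3,7,11,15,19,23,27,31,35,39-decamethyltetraconta-2,6,10,14,18,22,26,30,38-nonaen-1-ol F3. PBr3 (Et2O, −10 °C) should give the corresponding 1-bromide F4, and Me3SnLi (THF, −78 °C) the corresponding trimethyl(allyl)stannane F5. BF3·OEt2-promoted allylation of F2 with F5 (CH2Cl2, −78 °C), at the only free ring position, should give hydroquinone 27, which is oxidised as in step 15.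

2. Step 12. What may go wrong: poor regiocontrol in the propargyl/allenyl metallotropy (homopropargyl instead of allenyl carbinol), or attack at the methoxy-bearing ring carbons with loss of methoxide. The fallback sets out from 19 and returns at 23, replacing steps 12 and 13. 3-Chloro-1-lithiopropyne (from propargyl chloride and n-BuLi, Et2O, −78 °C) is added to 19 and the alkoxide is quenched with TMSCl, which should give 4-(3-chloroprop-1-yn-1-yl)-2,3-dimethoxy-4-[(trimethylsilyl)oxy]cyclobut-2-en-1-one F6. Anti-SN2′ displacement of chloride with Me2CuLi (Et2O, −78 °C) then builds the methylallene by C–CH3 bond formation and should give 23.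

3. Step 10. What may go wrong: competing γ-attack (SN2′) giving a branched 1,1-disubstituted olefin, erosion of the E geometry, or homocoupling of the Grignard reagent. The fallback sets out from 15 and 14 and returns at 17. From 15, PhSO2Na (DMF, rt) should give {[(3R)-3,7-dimethyloct-6-en-1-yl]sulfonyl}benzene F7. Its α-lithio derivative (n-BuLi, THF–DMPU, −78 °C) is alkylated by 14 to give the 32-(benzenesulfonyl) derivative of 17 F8 (epimers at the sulfonyl carbon). Reductive desulfonylation with Na(Hg), Na2HPO4, MeOH–THF, −20 °C should give 17, which continues with step 11.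

**Further compounds**

F1 | step 14 | 4-hydroxy-2,3-dimethoxy-4-(prop-1-yn-1-yl)cyclobut-2-en-1-one | `COC1=C(OC)C(O)(C#CC)C1=O`
F2 | step 14 | 2,3-dimethoxy-5-methylcyclohexa-2,5-diene-1,4-dione | `COC1=C(OC)C(=O)C(C)=CC1=O`
F3 | step 14 | (2E,6E,10E,14E,18E,22E,26E,30E,35S)-3,7,11,15,19,23,27,31,35,39-decamethyltetraconta-2,6,10,14,18,22,26,30,38-nonaen-1-ol | `OC/C=C(\C)CC/C=C(\C)CC/C=C(\C)CC/C=C(\C)CC/C=C(\C)CC/C=C(\C)CC/C=C(\C)CC/C=C(\C)CCC[C@H](C)CCC=C(C)C`
F4 | step 14 | (2E,6E,10E,14E,18E,22E,26E,30E,35S)-1-bromo-3,7,11,15,19,23,27,31,35,39-decamethyltetraconta-2,6,10,14,18,22,26,30,38-nonaene | `BrC/C=C(\C)CC/C=C(\C)CC/C=C(\C)CC/C=C(\C)CC/C=C(\C)CC/C=C(\C)CC/C=C(\C)CC/C=C(\C)CCC[C@H](C)CCC=C(C)C`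
F5 | step 14 | trimethyl[(2E,6E,10E,14E,18E,22E,26E,30E,35S)-3,7,11,15,19,23,27,31,35,39-decamethyltetraconta-2,6,10,14,18,22,26,30,38-nonaen-1-yl]stannane | `C[Sn](C)(C)C/C=C(\C)CC/C=C(\C)CC/C=C(\C)CC/C=C(\C)CC/C=C(\C)CC/C=C(\C)CC/C=C(\C)CC/C=C(\C)CCC[C@H](C)CCC=C(C)C`
F6 | step 12 | 4-(3-chloroprop-1-yn-1-yl)-2,3-dimethoxy-4-[(trimethylsilyl)oxy]cyclobut-2-en-1-one | `COC1=C(OC)C(O[Si](C)(C)C)(C#CCCl)C1=O`
F7 | step 10 | {[(3R)-3,7-dimethyloct-6-en-1-yl]sulfonyl}benzene | `O=S(=O)(CC[C@H](C)CCC=C(C)C)c1ccccc1`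
F8 | step 10 | 32-(benzenesulfonyl) derivative of 17 (epimers at C32; methyl-bearing centre as in 15) | `C[Si](C)(C)C#CCC/C=C(\C)CC/C=C(\C)CC/C=C(\C)CC/C=C(\C)CC/C=C(\C)CC/C=C(\C)CC/C=C(\C)CC(S(=O)(=O)c1ccccc1)C[C@H](C)CCC=C(C)C`
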